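## Retrosynthetic overview

1. The chalcone C=C is cut last: acid-mediated Claisen–Schmidt condensation of an 8-acetyl-4-phenyl-dihydrocoumarin with 4-hydroxybenzaldehyde.
2. The lactone C–O bond is cut back to an ortho-hydroxyaryl propanoate. A single benzyl ether on the oxygen para to the acetyl group leaves only the correct phenol next to the side chain.
3. Key bond C4–C4a: the β-carbon of ethyl cinnamate, normally an electrophile, is used as a nucleophile in the form of an enantioenriched β-boryl ester (a chiral homoenolate equivalent). It is joined to the equally electrophilic iodine-bearing carbon of an iodinated acylphloroglucinol, and the carbon–boron centre is carried over with retention to become C4.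
4. Ring order: the three benzene rings are bought (phloroacetophenone, ethyl cinnamate, 4-hydroxybenzaldehyde). The lactone is the only ring formed, in the same operation as the key coupling.

Assumption: the copper/ferrocenyl bisphosphine borylation is taken to give the (S)-boronate with the (R,Sp) ligand (so the (S,Rp) ligand is used), and the coupling is taken to go with retention as benzylic pinacol boronates do; both are checked by oxidising a sample of the boronate to the known β-hydroxy ester and by the chiroptical data of the lactone.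

## Route

Step 1
Reactants: 1 1-(2,4,6-trihydroxyphenyl)ethan-1-one (phloroacetophenone)
Product: 2 1-[4-(benzyloxy)-2,6-dihydroxyphenyl]ethan-1-one
Conditions: BnBr (1.0 equiv), K2CO3 (1.0 equiv), DMF, 0 °C to rt
Reagents that add atoms: benzyl bromide, BrCc1ccccc1
Why: Williamson ether synthesis; the 4-hydroxyl is the most acidic phenol and the only one not hydrogen-bonded to the acetyl carbonyl, so one equivalent each of base and bromide alkylates it first and leaves the two equivalent ortho phenols free.

Step 2
Reactants: 2 1-[4-(benzyloxy)-2,6-dihydroxyphenyl]ethan-1-one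
Product: 3 1-[4-(benzyloxy)-2,6-dihydroxy-3-iodophenyl]ethan-1-one
Conditions: N-iodosuccinimide (1.0 equiv), DMF, −20 to 0 °C, dark
Reagents that add atoms: N-iodosuccinimide, O=C1CCC(=O)N1I
Why: Electrophilic aromatic iodination; the two open ring positions of 2 are equivalent by symmetry and strongly activated, so one equivalent of reagent at low temperature gives a single mono-iodide with iodine between a free phenol and the benzyl ether.

Step 3
Reactants: 4 ethyl (2E)-3-phenylprop-2-enoate (ethyl cinnamate)
Product: 5 ethyl (3R)-3-phenyl-3-(4,4,5,5-tetramethyl-1,3,2-dioxaborolan-2-yl)propanoate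
Conditions: B2pin2 (1.1 equiv), CuCl (3 mol %), NaOtBu (3 mol %), (S)-1-[(Rp)-2-(diphenylphosphino)ferrocenyl]ethyldicyclohexylphosphine (4 mol %), MeOH (2 equiv), THF, rt
Reagents that add atoms: bis(pinacolato)diboron, CC1(C)OB(OC1(C)C)B1OC(C)(C)C(C)(C)O1
Why: Copper-catalysed enantioselective conjugate borylation (β-boration); the chiral bisphosphine boryl complex of monovalent copper delivers boron to one face of the β-carbon and methanol protonates the copper enolate, which sets the (R) carbon–boron centre (about 90% ee expected) and turns the normally electrophilic β-carbon into a nucleophilic homoenolate equivalent.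

Step 4
Reactants: 3 1-[4-(benzyloxy)-2,6-dihydroxy-3-iodophenyl]ethan-1-one; 5 ethyl (3R)-3-phenyl-3-(4,4,5,5-tetramethyl-1,3,2-dioxaborolan-2-yl)propanoate (1.5 equiv)
Product: 7 (4R)-8-acetyl-5-(benzyloxy)-7-hydroxy-4-phenyl-3,4-dihydro-2H-chromen-2-one, via open-chain ethyl ester 6 (not isolated)
Conditions: Pd2(dba)3 (5 mol %), PPh3 (80 mol %), Ag2O (1.5 equiv), DME, 85 °C, 24 h; filter; TsOH·H2O (10 mol %), toluene, 80 °C
Reagents that add atoms: none
Why: Proposed new method: the closest known reaction is the stereoretentive Suzuki–Miyaura coupling of enantioenriched secondary benzylic pinacol boronates with aryl iodides under Ag2O and excess PPh3, not yet shown for a β-ester boronate with a doubly ortho-substituted iodophenol; zerovalent palladium inserts into the carbon–iodine bond of 3, Ag2O-assisted transmetalation of the benzylic carbon–boron bond of 5 goes through a closed Pd–O–B transition state (possibly helped by the neighbouring phenoxide binding boron) with retention, and reductive elimination, favoured by the two ortho substituents, forms C4–C4a so that the (R) carbon–boron centre becomes the (R) carbon–aryl centre, while the high phosphine loading and ester chelation hold back β-hydride elimination to cinnamate, and acid then closes the lactone onto the only free phenol beside the new side chain.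

Step 5
Reactants: 7 (4R)-8-acetyl-5-(benzyloxy)-7-hydroxy-4-phenyl-3,4-dihydro-2H-chromen-2-one
Product: 8 (4R)-8-acetyl-5,7-dihydroxy-4-phenyl-3,4-dihydro-2H-chromen-2-one
Conditions: H2 (1 atm), Pd/C (10 wt %), EtOAc, rt
Reagents that add atoms: none
Why: Hydrogenolysis of the aryl benzyl ether over palladium on carbon; the lactone, the ortho-hydroxyaryl ketone and C4 (no benzylic heteroatom) are inert at 1 atm and room temperature, and the step is placed before the enone exists.

Step 6
Reactants: 8 (4R)-8-acetyl-5,7-dihydroxy-4-phenyl-3,4-dihydro-2H-chromen-2-one; 9 4-hydroxybenzaldehyde (1.2 equiv)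
Product: 11 (4R)-5,7-dihydroxy-8-[(2E)-3-(4-hydroxyphenyl)prop-2-enoyl]-4-phenyl-3,4-dihydro-2H-chromen-2-one, via aldol adduct 10 (not isolated)
Conditions: BF3·OEt2 (0.5 equiv), 1,4-dioxane, rt; then H2O
Reagents that add atoms: none
Why: BF3·OEt2-mediated Claisen–Schmidt (acid-mediated aldol) condensation; boron activation of the ortho-hydroxyaryl ketone lets its enol add to the aldehyde and the adduct dehydrates to the conjugated (E)-enone under thermodynamic control, free phenols are tolerated, and without base or nucleophilic solvent the lactone is not opened (no regiochemical scrambling) and C4 is untouched.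

Note on enantiopurity: lactone 7 is expected to be crystalline, and one recrystallisation at that stage is planned to raise the ee before the last two steps.

## Compound list

1 | 1-(2,4,6-trihydroxyphenyl)ethan-1-one | CC(=O)c1c(O)cc(O)cc1O | starting material
2 | 1-[4-(benzyloxy)-2,6-dihydroxyphenyl]ethan-1-one | CC(=O)c1c(O)cc(OCc2ccccc2)cc1O | intermediate
3 | 1-[4-(benzyloxy)-2,6-dihydroxy-3-iodophenyl]ethan-1-one | CC(=O)c1c(O)cc(OCc2ccccc2)c(I)c1O | intermediate
4 | ethyl (2E)-3-phenylprop-2-enoate | CCOC(=O)/C=C/c1ccccc1 | starting material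
5 | ethyl (3R)-3-phenyl-3-(4,4,5,5-tetramethyl-1,3,2-dioxaborolan-2-yl)propanoate | CCOC(=O)C[C@H](c1ccccc1)B1OC(C)(C)C(C)(C)O1 | intermediate
6 | ethyl (3R)-3-[3-acetyl-6-(benzyloxy)-2,4-dihydroxyphenyl]-3-phenylpropanoate | CCOC(=O)C[C@H](c1ccccc1)c1c(O)c(C(C)=O)c(O)cc1OCc1ccccc1 | intermediate (not isolated)
7 | (4R)-8-acetyl-5-(benzyloxy)-7-hydroxy-4-phenyl-3,4-dihydro-2H-chromen-2-one | O=C1C[C@H](c2ccccc2)c2c(OCc3ccccc3)cc(O)c(C(C)=O)c2O1 | intermediate
8 | (4R)-8-acetyl-5,7-dihydroxy-4-phenyl-3,4-dihydro-2H-chromen-2-one | O=C1C[C@H](c2ccccc2)c2c(O)cc(O)c(C(C)=O)c2O1 | intermediate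
9 | 4-hydroxybenzaldehyde | O=Cc1ccc(O)cc1 | starting material
10 | (4R)-5,7-dihydroxy-8-[3-hydroxy-3-(4-hydroxyphenyl)propanoyl]-4-phenyl-3,4-dihydro-2H-chromen-2-one (both carbinol epimers) | O=C1C[C@H](c2ccccc2)c2c(O)cc(O)c(C(=O)CC(O)c3ccc(O)cc3)c2O1 | intermediate (not isolated)
11 | (4R)-5,7-dihydroxy-8-[(2E)-3-(4-hydroxyphenyl)prop-2-enoyl]-4-phenyl-3,4-dihydro-2H-chromen-2-one | O=C1C[C@H](c2ccccc2)c2c(O)cc(O)c(C(=O)/C=C/c3ccc(O)cc3)c2O1 | target

## Step count and risks

Total steps: 6. Longest linear sequence: 5 (1 → 2 → 3 → 7 → 8 → 11); step 3 is a one-step branch.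

**Step 4 (most likely to fail).** The iodide is flanked by two oxygen substituents and carries free phenols. Transmetalation may be slow, protodeiodination and β-hydride elimination to ethyl cinnamate compete, and some stereochemical fidelity may be lost.
The fallback sets out from 2 and comes back to the route at 7. It keeps the homoenolate logic but moves the boron to the hindered fragment, so that the electrophile is unhindered iodobenzene.
- Phenol 2 and ethyl propiolate (Pd(OAc)2 cat., CF3CO2H/CH2Cl2, rt; hydroarylation of the alkyne by the free ring position) give ethyl (2Z)-3-[3-acetyl-6-(benzyloxy)-2,4-dihydroxyphenyl]prop-2-enoate F1. It is not isolated, because the neighbouring free phenol closes at once to the coumarin 8-acetyl-5-(benzyloxy)-7-hydroxy-2H-chromen-2-one F2.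
- Copper-catalysed enantioselective conjugate borylation of F2 (CuCl, NaOtBu, the ferrocenyl bisphosphine enantiomer that gives the (S) centre, B2pin2, MeOH, THF) gives (4S)-8-acetyl-5-(benzyloxy)-7-hydroxy-4-(4,4,5,5-tetramethyl-1,3,2-dioxaborolan-2-yl)-3,4-dihydro-2H-chromen-2-one F3.
- Coupling of F3 with iodobenzene under the step 4 conditions (Pd2(dba)3, PPh3, Ag2O, DME, 85 °C), again with retention, puts the phenyl group on C4 and gives 7.

**Step 6.** The aldehyde may attack the electron-rich C6 position under Lewis acid, the 7-hydroxyl may add to the enone (flavanone-type cyclisation), or conversion may stall on the polyphenol.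
The fallback sets out from 7 and comes back to the route at 11.
- 7 and 4-(benzyloxy)benzaldehyde under KOH, EtOH/H2O, rt: hydroxide opens the lactone and the condensation runs on the carboxylate, giving (3R)-3-[6-(benzyloxy)-3-[(2E)-3-[4-(benzyloxy)phenyl]prop-2-enoyl]-2,4-dihydroxyphenyl]-3-phenylpropanoic acid F4.
- Acidification to pH 2 and brief warming with TsOH in toluene re-close the lactone onto the only free phenol beside the side chain (the para oxygen is still benzylated). This gives (4R)-5-(benzyloxy)-8-[(2E)-3-[4-(benzyloxy)phenyl]prop-2-enoyl]-7-hydroxy-4-phenyl-3,4-dihydro-2H-chromen-2-one F5.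
- BCl3 with pentamethylbenzene, CH2Cl2, −78 °C cleaves both benzyl ethers without touching the enone and gives 11.

**Step 1.** Over-benzylation to the 2,4-diether and C-benzylation of the phloroglucinol ring can erode the yield of the mono-ether.
The fallback sets out from 1 and comes back to the route at 8. It replaces the benzyl ether by a bulky silyl ether, which goes on oxygen only and comes off with fluoride.
- 1 with TIPSCl (1.05 equiv), imidazole, DMF, 0 °C gives 1-[2,6-dihydroxy-4-(triisopropylsilyloxy)phenyl]ethan-1-one F6.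
- N-Iodosuccinimide as in step 2 gives 1-[2,6-dihydroxy-3-iodo-4-(triisopropylsilyloxy)phenyl]ethan-1-one F7.
- Coupling with 5 under the step 4 conditions gives ethyl (3R)-3-[3-acetyl-2,4-dihydroxy-6-(triisopropylsilyloxy)phenyl]-3-phenylpropanoate F8, not isolated, which lactonises to (4R)-8-acetyl-7-hydroxy-4-phenyl-5-(triisopropylsilyloxy)-3,4-dihydro-2H-chromen-2-one F9.
- HF·pyridine, THF, 0 °C removes the silyl group and gives 8.

## Further compounds

F1 | step 4 | ethyl (2Z)-3-[3-acetyl-6-(benzyloxy)-2,4-dihydroxyphenyl]prop-2-enoate | CCOC(=O)/C=C\c1c(O)c(C(C)=O)c(O)cc1OCc1ccccc1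
F2 | step 4 | 8-acetyl-5-(benzyloxy)-7-hydroxy-2H-chromen-2-one | O=C1C=Cc2c(OCc3ccccc3)cc(O)c(C(C)=O)c2O1
F3 | step 4 | (4S)-8-acetyl-5-(benzyloxy)-7-hydroxy-4-(4,4,5,5-tetramethyl-1,3,2-dioxaborolan-2-yl)-3,4-dihydro-2H-chromen-2-one | O=C1C[C@H](B2OC(C)(C)C(C)(C)O2)c2c(OCc3ccccc3)cc(O)c(C(C)=O)c2O1
F4 | step 6 | (3R)-3-[6-(benzyloxy)-3-[(2E)-3-[4-(benzyloxy)phenyl]prop-2-enoyl]-2,4-dihydroxyphenyl]-3-phenylpropanoic acid | OC(=O)C[C@H](c1ccccc1)c1c(O)c(C(=O)/C=C/c2ccc(OCc3ccccc3)cc2)c(O)cc1OCc1ccccc1
F5 | step 6 | (4R)-5-(benzyloxy)-8-[(2E)-3-[4-(benzyloxy)phenyl]prop-2-enoyl]-7-hydroxy-4-phenyl-3,4-dihydro-2H-chromen-2-one | O=C1C[C@H](c2ccccc2)c2c(OCc3ccccc3)cc(O)c(C(=O)/C=C/c3ccc(OCc4ccccc4)cc3)c2O1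
F6 | step 1 | 1-[2,6-dihydroxy-4-(triisopropylsilyloxy)phenyl]ethan-1-one | CC(=O)c1c(O)cc(O[Si](C(C)C)(C(C)C)C(C)C)cc1O
F7 | step 1 | 1-[2,6-dihydroxy-3-iodo-4-(triisopropylsilyloxy)phenyl]ethan-1-one | CC(=O)c1c(O)cc(O[Si](C(C)C)(C(C)C)C(C)C)c(I)c1O
F8 | step 1 | ethyl (3R)-3-[3-acetyl-2,4-dihydroxy-6-(triisopropylsilyloxy)phenyl]-3-phenylpropanoate | CCOC(=O)C[C@H](c1ccccc1)c1c(O)c(C(C)=O)c(O)cc1O[Si](C(C)C)(C(C)C)C(C)C
F9 | step 1 | (4R)-8-acetyl-7-hydroxy-4-phenyl-5-(triisopropylsilyloxy)-3,4-dihydro-2H-chromen-2-one | O=C1C[C@H](c2ccccc2)c2c(O[Si](C(C)C)(C(C)C)C(C)C)cc(O)c(C(C)=O)c2O1
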